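**Retrosynthetic overview**
1. Target 28 ⇐ acetal hydrolysis, desilylation and esterification ⇐ dihydropyranylacetic acid 22 + bis-silylated hydroxytyrosol 25.
2. The dihydropyran (the only ring made) ⇐ O1–C6 cyclodehydration of a δ-hydroxy α-formyl ester; C6 comes from methyl formate by Claisen formylation of open-chain ester 17.
3. C2 and C3 ⇐ Evans syn-aldol of imide 11 with acetaldehyde (C2–C3 bond).
4. C4 and the C4–C5 bond ⇐ enantioselective intermolecular Michael addition of malonate 4 to enal 3 (the fragment union); 3 ⇐ cross-metathesis of 1 with crotonaldehyde.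
5. Ring order: all three stereocentres are set on the open chain (Michael, then aldol), then the single ring closure; the arene is bought.

Assumption: the SMILES is taken as drawn, i.e. methyl (2S,3R,4R)-4-{2-[2-(3,4-dihydroxyphenyl)ethoxy]-2-oxoethyl}-3-formyl-2-methyl-3,4-dihydro-2H-pyran-5-carboxylate (ring substituents all trans; pyran numbering O1, C2 Me, C3 CHO, C4 side chain, C5 CO2Me, C6).

**Route**

Step 1
Reactants: 1 4-(benzyloxy)but-1-ene; 2 (E)-but-2-enal
Product: 3 (E)-5-(benzyloxy)pent-2-enal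
Conditions: second-generation Hoveyda–Grubbs catalyst RuCl2(H2IMes)(=CH-C6H4-2-O-i-Pr) (2 mol %), 2 (5 equiv), CH2Cl2, 40 °C
Reagents that add atoms: none
Why: Olefin cross-metathesis of a terminal alkene with excess crotonaldehyde gives the conjugated E-enal under thermodynamic control.

Step 2
Reactants: 3 (E)-5-(benzyloxy)pent-2-enal; 4 tert-butyl methyl malonate
Product: 5 1-tert-butyl 3-methyl 2-[(3R)-5-(benzyloxy)-1-oxopentan-3-yl]propanedioate
Conditions: (S)-2-[diphenyl(trimethylsilyloxy)methyl]pyrrolidine (10 mol %), PhCO2H (10 mol %), EtOH, 0 °C → rt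
Reagents that add atoms: none
Why: Iminium-catalysed asymmetric Michael addition (Jørgensen–Hayashi catalyst), in which the CPh2(OTMS) group shields one face of the s-trans E-iminium ion so the malonate adds to the open face of the β-carbon and sets the future C4 as R.

Step 3
Reactants: 5 1-tert-butyl 3-methyl 2-[(3R)-5-(benzyloxy)-1-oxopentan-3-yl]propanedioate
Product: 6 (3R)-5-(benzyloxy)-3-[1-(tert-butoxy)-3-methoxy-1,3-dioxopropan-2-yl]pentanoic acid
Conditions: NaClO2, NaH2PO4, 2-methylbut-2-ene, t-BuOH/H2O, 0 °C → rt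
Reagents that add atoms: sodium chlorite, [Na+].[O-]Cl=O
Why: Pinnick oxidation takes the aldehyde to the acid without touching the malonate or the stereocentre.

Step 4
Reactants: 6 (3R)-5-(benzyloxy)-3-[1-(tert-butoxy)-3-methoxy-1,3-dioxopropan-2-yl]pentanoic acid
Product: 8 (3R)-5-(benzyloxy)-3-(2-methoxy-2-oxoethyl)pentanoic acid, via malonic half-acid 7 (not isolated)
Conditions: TFA, CH2Cl2, rt; evaporate; pyridine, 100 °C
Reagents that add atoms: none
Why: Acidolysis of the tert-butyl ester and thermal decarboxylation of the malonic half-acid leave one CH2CO2Me arm, so the acid and ester arms stay distinct and the centre stays defined.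

Step 5
Reactants: 8 (3R)-5-(benzyloxy)-3-(2-methoxy-2-oxoethyl)pentanoic acid; 9 (4R)-4-benzyl-1,3-oxazolidin-2-one
Product: 11 methyl (3R)-5-(benzyloxy)-3-{2-[(4R)-4-benzyl-2-oxo-1,3-oxazolidin-3-yl]-2-oxoethyl}pentanoate, via mixed pivalic anhydride 10 (not isolated)
Conditions: PivCl, Et3N, THF, −20 °C; then 9, LiCl, −20 °C → rt
Reagents that add atoms: none
Why: N-acylation of the oxazolidinone through the mixed anhydride (LiCl/Et3N variant) is mild enough not to scramble the acid and ester arms.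

Step 6
Reactants: 11 methyl (3R)-5-(benzyloxy)-3-{2-[(4R)-4-benzyl-2-oxo-1,3-oxazolidin-3-yl]-2-oxoethyl}pentanoate; 12 acetaldehyde
Product: 13 methyl (3S)-5-(benzyloxy)-3-[(2R,3S)-1-[(4R)-4-benzyl-2-oxo-1,3-oxazolidin-3-yl]-3-hydroxy-1-oxobutan-2-yl]pentanoate
Conditions: Bu2BOTf, i-Pr2NEt, CH2Cl2, −78 → 0 °C; 12 (3 equiv), −78 → 0 °C; then pH 7 buffer, MeOH, H2O2
Reagents that add atoms: none
Why: Evans syn-aldol reaction, in which the Z-boron enolate reacts through a Zimmerman–Traxler chair on the face away from the auxiliary benzyl group, setting future C3 (R) and C2 (S); any minor C4 epimer from step 2 is removed here as a diastereomer.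

Step 7
Reactants: 13 methyl (3S)-5-(benzyloxy)-3-[(2R,3S)-1-[(4R)-4-benzyl-2-oxo-1,3-oxazolidin-3-yl]-3-hydroxy-1-oxobutan-2-yl]pentanoate
Product: 14 methyl (3S)-5-(benzyloxy)-3-[(2R,3S)-1-[(4R)-4-benzyl-2-oxo-1,3-oxazolidin-3-yl]-3-{[tert-butyl(dimethyl)silyl]oxy}-1-oxobutan-2-yl]pentanoate
Conditions: TBSOTf, 2,6-lutidine, CH2Cl2, −78 → 0 °C
Reagents that add atoms: tert-butyldimethylsilyl triflate, CC(C)(C)[Si](C)(C)OS(=O)(=O)C(F)(F)F
Why: Silyl ether protection of the secondary alcohol blocks retro-aldol and lactonisation in the following steps.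

Step 8
Reactants: 14 methyl (3S)-5-(benzyloxy)-3-[(2R,3S)-1-[(4R)-4-benzyl-2-oxo-1,3-oxazolidin-3-yl]-3-{[tert-butyl(dimethyl)silyl]oxy}-1-oxobutan-2-yl]pentanoate
Product: 15 methyl (3S)-5-(benzyloxy)-3-[(2R,3S)-3-{[tert-butyl(dimethyl)silyl]oxy}-1-(ethylsulfanyl)-1-oxobutan-2-yl]pentanoate
Conditions: EtSH, n-BuLi, THF, 0 °C
Reagents that add atoms: ethanethiol, CCS
Why: Thiolate transacylation cleaves the exocyclic imide carbonyl selectively (soft, weakly basic nucleophile), leaving the methyl ester and the α-centre intact and returning the auxiliary.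

Step 9
Reactants: 15 methyl (3S)-5-(benzyloxy)-3-[(2R,3S)-3-{[tert-butyl(dimethyl)silyl]oxy}-1-(ethylsulfanyl)-1-oxobutan-2-yl]pentanoate
Product: 17 methyl (3S)-5-(benzyloxy)-3-[(2R,3S)-3-{[tert-butyl(dimethyl)silyl]oxy}-1,1-dimethoxybutan-2-yl]pentanoate, via aldehyde 16 (not isolated)
Conditions: Et3SiH, Pd/C (10 %), acetone, rt; filter; then HC(OMe)3, PPTS, MeOH, rt
Reagents that add atoms: trimethyl orthoformate, COC(OC)OC
Why: Fukuyama reduction gives the aldehyde without touching the ester, and immediate acetalisation masks it before it can epimerise or eliminate.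

Step 10
Reactants: 17 methyl (3S)-5-(benzyloxy)-3-[(2R,3S)-3-{[tert-butyl(dimethyl)silyl]oxy}-1,1-dimethoxybutan-2-yl]pentanoate
Product: 20 methyl (2S,3R,4R)-4-[2-(benzyloxy)ethyl]-3-(dimethoxymethyl)-2-methyl-3,4-dihydro-2H-pyran-5-carboxylate, via formyl ester 18 (not isolated), via hydroxy formyl ester 19 (not isolated)
Conditions: LiN(i-Pr)2, THF, −78 °C; HCO2Me, −78 → 0 °C; AcOH; then HCl (1.25 M in MeOH), HC(OMe)3, 0 → 40 °C
Reagents that add atoms: methyl formate, COC=O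
Why: Crossed Claisen condensation formylates the only enolisable position, then acid removes the silyl group and the freed hydroxyl condenses with the formyl ester (Korte-type cyclodehydration) to the conjugated dihydropyran; anhydrous methanol keeps C3 as its dimethyl acetal and no stereocentre is touched.

Step 11
Reactants: 20 methyl (2S,3R,4R)-4-[2-(benzyloxy)ethyl]-3-(dimethoxymethyl)-2-methyl-3,4-dihydro-2H-pyran-5-carboxylate
Product: 21 methyl (2S,3R,4R)-3-(dimethoxymethyl)-4-(2-hydroxyethyl)-2-methyl-3,4-dihydro-2H-pyran-5-carboxylate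
Conditions: H2 (1 atm), Pd/C (10 %), EtOAc, rt
Reagents that add atoms: none
Why: Hydrogenolysis cleaves the benzyl ether while the push-pull enol ether double bond is inert under these mild neutral conditions.

Step 12
Reactants: 21 methyl (2S,3R,4R)-3-(dimethoxymethyl)-4-(2-hydroxyethyl)-2-methyl-3,4-dihydro-2H-pyran-5-carboxylate
Product: 22 2-[(2S,3R,4R)-3-(dimethoxymethyl)-5-(methoxycarbonyl)-2-methyl-3,4-dihydro-2H-pyran-4-yl]acetic acid
Conditions: TEMPO (cat.), NaClO2, NaOCl (cat.), MeCN/phosphate buffer pH 6.7, 35 °C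
Reagents that add atoms: sodium chlorite, [Na+].[O-]Cl=O
Why: TEMPO/chlorite (Zhao) oxidation takes the primary alcohol to the acid at near-neutral pH, sparing the acetal and the enol ether.

Step 13
Reactants: 23 methyl 2-(3,4-dihydroxyphenyl)acetate
Product: 24 methyl 2-(3,4-bis{[tert-butyl(dimethyl)silyl]oxy}phenyl)acetate
Conditions: TBSCl, imidazole, DMF, rt
Reagents that add atoms: tert-butyldimethylsilyl chloride, CC(C)(C)[Si](C)(C)Cl
Why: Standard silyl ether formation protects both phenols against the later oxidation-sensitive and acylating steps.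

Step 14
Reactants: 24 methyl 2-(3,4-bis{[tert-butyl(dimethyl)silyl]oxy}phenyl)acetate
Product: 25 2-(3,4-bis{[tert-butyl(dimethyl)silyl]oxy}phenyl)ethan-1-ol
Conditions: i-Bu2AlH, CH2Cl2, −78 → 0 °C; aq. KNaC4H4O6
Reagents that add atoms: none
Why: Hydride reduction of the ester to the primary alcohol at low temperature leaves the aryl silyl ethers intact.

Step 15
Reactants: 22 2-[(2S,3R,4R)-3-(dimethoxymethyl)-5-(methoxycarbonyl)-2-methyl-3,4-dihydro-2H-pyran-4-yl]acetic acid; 25 2-(3,4-bis{[tert-butyl(dimethyl)silyl]oxy}phenyl)ethan-1-ol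
Product: 26 methyl (2S,3R,4R)-4-[2-(2-{3,4-bis[(tert-butyldimethylsilyl)oxy]phenyl}ethoxy)-2-oxoethyl]-3-(dimethoxymethyl)-2-methyl-3,4-dihydro-2H-pyran-5-carboxylate
Conditions: EDC·HCl, DMAP (cat.), CH2Cl2, 0 °C → rt
Reagents that add atoms: none
Why: Steglich-type carbodiimide esterification joins the acid to the primary alcohol without touching the acetal or the conjugated ester.

Step 16
Reactants: 26 methyl (2S,3R,4R)-4-[2-(2-{3,4-bis[(tert-butyldimethylsilyl)oxy]phenyl}ethoxy)-2-oxoethyl]-3-(dimethoxymethyl)-2-methyl-3,4-dihydro-2H-pyran-5-carboxylate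
Product: 27 methyl (2S,3R,4R)-4-{2-[2-(3,4-dihydroxyphenyl)ethoxy]-2-oxoethyl}-3-(dimethoxymethyl)-2-methyl-3,4-dihydro-2H-pyran-5-carboxylate
Conditions: Bu4NF, AcOH, THF, 0 °C
Reagents that add atoms: none
Why: Buffered fluoride desilylation frees the catechol while the aldehyde is still masked, so nothing base-sensitive is exposed.

Step 17
Reactants: 27 methyl (2S,3R,4R)-4-{2-[2-(3,4-dihydroxyphenyl)ethoxy]-2-oxoethyl}-3-(dimethoxymethyl)-2-methyl-3,4-dihydro-2H-pyran-5-carboxylate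
Product: 28 methyl (2S,3R,4R)-4-{2-[2-(3,4-dihydroxyphenyl)ethoxy]-2-oxoethyl}-3-formyl-2-methyl-3,4-dihydro-2H-pyran-5-carboxylate
Conditions: 1 M aq. HCl, THF, 0 °C → rt
Reagents that add atoms: water, O
Why: Mild acid-catalysed acetal hydrolysis releases the aldehyde; the all-trans arrangement is the thermodynamically preferred one and no base is present that could open the ring by retro-oxa-Michael reaction.

**Compound list**

1 | 4-(benzyloxy)but-1-ene | C=CCCOCc1ccccc1 | starting material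
2 | (E)-but-2-enal (crotonaldehyde) | C/C=C/C=O | starting material
3 | (E)-5-(benzyloxy)pent-2-enal | O=C/C=C/CCOCc1ccccc1 | intermediate
4 | tert-butyl methyl malonate | COC(=O)CC(=O)OC(C)(C)C | starting material
5 | 1-tert-butyl 3-methyl 2-[(3R)-5-(benzyloxy)-1-oxopentan-3-yl]propanedioate (both epimers at the malonate carbon) | O=CC[C@H](C(C(=O)OC)C(=O)OC(C)(C)C)CCOCc1ccccc1 | intermediate
6 | (3R)-5-(benzyloxy)-3-[1-(tert-butoxy)-3-methoxy-1,3-dioxopropan-2-yl]pentanoic acid | OC(=O)C[C@H](C(C(=O)OC)C(=O)OC(C)(C)C)CCOCc1ccccc1 | intermediate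
7 | 2-[(2R)-4-(benzyloxy)-1-carboxybutan-2-yl]-3-methoxy-3-oxopropanoic acid (malonic half-acid) | OC(=O)C[C@H](C(C(=O)OC)C(=O)O)CCOCc1ccccc1 | intermediate (not isolated)
8 | (3R)-5-(benzyloxy)-3-(2-methoxy-2-oxoethyl)pentanoic acid | OC(=O)C[C@H](CC(=O)OC)CCOCc1ccccc1 | intermediate
9 | (4R)-4-benzyl-1,3-oxazolidin-2-one | O=C1N[C@H](Cc2ccccc2)CO1 | starting material
10 | (3S)-5-(benzyloxy)-3-(2-methoxy-2-oxoethyl)pentanoic 2,2-dimethylpropanoic anhydride (mixed pivalic anhydride) | CC(C)(C)C(=O)OC(=O)C[C@H](CC(=O)OC)CCOCc1ccccc1 | intermediate (not isolated)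
11 | methyl (3R)-5-(benzyloxy)-3-{2-[(4R)-4-benzyl-2-oxo-1,3-oxazolidin-3-yl]-2-oxoethyl}pentanoate | COC(=O)C[C@@H](CC(=O)N1[C@H](Cc2ccccc2)COC1=O)CCOCc1ccccc1 | intermediate
12 | acetaldehyde | CC=O | starting material
13 | methyl (3S)-5-(benzyloxy)-3-[(2R,3S)-1-[(4R)-4-benzyl-2-oxo-1,3-oxazolidin-3-yl]-3-hydroxy-1-oxobutan-2-yl]pentanoate | C[C@H](O)[C@H](C(=O)N1[C@H](Cc2ccccc2)COC1=O)[C@H](CC(=O)OC)CCOCc1ccccc1 | intermediate
14 | methyl (3S)-5-(benzyloxy)-3-[(2R,3S)-1-[(4R)-4-benzyl-2-oxo-1,3-oxazolidin-3-yl]-3-{[tert-butyl(dimethyl)silyl]oxy}-1-oxobutan-2-yl]pentanoate | C[C@H](O[Si](C)(C)C(C)(C)C)[C@H](C(=O)N1[C@H](Cc2ccccc2)COC1=O)[C@H](CC(=O)OC)CCOCc1ccccc1 | intermediate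
15 | methyl (3S)-5-(benzyloxy)-3-[(2R,3S)-3-{[tert-butyl(dimethyl)silyl]oxy}-1-(ethylsulfanyl)-1-oxobutan-2-yl]pentanoate | C[C@H](O[Si](C)(C)C(C)(C)C)[C@H](C(=O)SCC)[C@H](CC(=O)OC)CCOCc1ccccc1 | intermediate
16 | methyl (3S)-5-(benzyloxy)-3-[(2R,3S)-3-{[tert-butyl(dimethyl)silyl]oxy}-1-oxobutan-2-yl]pentanoate (aldehyde) | C[C@H](O[Si](C)(C)C(C)(C)C)[C@H](C=O)[C@H](CC(=O)OC)CCOCc1ccccc1 | intermediate (not isolated)
17 | methyl (3S)-5-(benzyloxy)-3-[(2R,3S)-3-{[tert-butyl(dimethyl)silyl]oxy}-1,1-dimethoxybutan-2-yl]pentanoate | C[C@H](O[Si](C)(C)C(C)(C)C)[C@H](C(OC)OC)[C@H](CC(=O)OC)CCOCc1ccccc1 | intermediate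
18 | methyl (3R)-5-(benzyloxy)-3-[(2R,3S)-3-{[tert-butyl(dimethyl)silyl]oxy}-1,1-dimethoxybutan-2-yl]-2-formylpentanoate (C2 epimers, largely enol; formyl ester) | C[C@H](O[Si](C)(C)C(C)(C)C)[C@H](C(OC)OC)[C@H](C(C=O)C(=O)OC)CCOCc1ccccc1 | intermediate (not isolated)
19 | methyl (3R)-5-(benzyloxy)-2-formyl-3-[(2R,3S)-3-hydroxy-1,1-dimethoxybutan-2-yl]pentanoate (hydroxy formyl ester) | C[C@H](O)[C@H](C(OC)OC)[C@H](C(C=O)C(=O)OC)CCOCc1ccccc1 | intermediate (not isolated)
20 | methyl (2S,3R,4R)-4-[2-(benzyloxy)ethyl]-3-(dimethoxymethyl)-2-methyl-3,4-dihydro-2H-pyran-5-carboxylate | COC(=O)C1=CO[C@@H](C)[C@H](C(OC)OC)[C@H]1CCOCc1ccccc1 | intermediate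
21 | methyl (2S,3R,4R)-3-(dimethoxymethyl)-4-(2-hydroxyethyl)-2-methyl-3,4-dihydro-2H-pyran-5-carboxylate | COC(=O)C1=CO[C@@H](C)[C@H](C(OC)OC)[C@H]1CCO | intermediate
22 | 2-[(2S,3R,4R)-3-(dimethoxymethyl)-5-(methoxycarbonyl)-2-methyl-3,4-dihydro-2H-pyran-4-yl]acetic acid | COC(=O)C1=CO[C@@H](C)[C@H](C(OC)OC)[C@H]1CC(=O)O | intermediate
23 | methyl 2-(3,4-dihydroxyphenyl)acetate | COC(=O)Cc1ccc(O)c(O)c1 | starting material
24 | methyl 2-(3,4-bis{[tert-butyl(dimethyl)silyl]oxy}phenyl)acetate | COC(=O)Cc1ccc(O[Si](C)(C)C(C)(C)C)c(O[Si](C)(C)C(C)(C)C)c1 | intermediate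
25 | 2-(3,4-bis{[tert-butyl(dimethyl)silyl]oxy}phenyl)ethan-1-ol | OCCc1ccc(O[Si](C)(C)C(C)(C)C)c(O[Si](C)(C)C(C)(C)C)c1 | intermediate
26 | methyl (2S,3R,4R)-4-[2-(2-{3,4-bis[(tert-butyldimethylsilyl)oxy]phenyl}ethoxy)-2-oxoethyl]-3-(dimethoxymethyl)-2-methyl-3,4-dihydro-2H-pyran-5-carboxylate | COC(=O)C1=CO[C@@H](C)[C@H](C(OC)OC)[C@H]1CC(=O)OCCc1ccc(O[Si](C)(C)C(C)(C)C)c(O[Si](C)(C)C(C)(C)C)c1 | intermediate
27 | methyl (2S,3R,4R)-4-{2-[2-(3,4-dihydroxyphenyl)ethoxy]-2-oxoethyl}-3-(dimethoxymethyl)-2-methyl-3,4-dihydro-2H-pyran-5-carboxylate | COC(=O)C1=CO[C@@H](C)[C@H](C(OC)OC)[C@H]1CC(=O)OCCc1ccc(O)c(O)c1 | intermediate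
28 | methyl (2S,3R,4R)-4-{2-[2-(3,4-dihydroxyphenyl)ethoxy]-2-oxoethyl}-3-formyl-2-methyl-3,4-dihydro-2H-pyran-5-carboxylate | COC(=O)C1=CO[C@@H](C)[C@H](C=O)[C@H]1CC(=O)OCCc1ccc(O)c(O)c1 | target

**Totals and risks**

Total step count: 17. Longest linear sequence: 15 steps (steps 1–12 and 15–17, from 1 to 28); steps 13–14 are the side branch to 25.

Step 2 (Michael addition) may give modest conversion or ee with this aliphatic enal and an unsymmetrical malonate. The fallback sets the centre by desymmetrisation instead; it sets out from 1 and comes back at 8. Cross-metathesis of 1 with methyl acrylate gives methyl (E)-5-(benzyloxy)pent-2-enoate F1. NaOMe-mediated Michael addition of dimethyl malonate then gives racemic trimethyl 2-[2-(benzyloxy)ethyl]propane-1,1,3-tricarboxylate F2. Saponification (aq. KOH), acidification and thermal decarboxylation give achiral 3-[2-(benzyloxy)ethyl]pentanedioic acid F3, and Ac2O closes it to 4-[2-(benzyloxy)ethyl]oxane-2,6-dione F4. Cinchona-alkaloid-catalysed methanolysis (Et2O, −40 °C) opens the anhydride enantioselectively to 8; of the pseudoenantiomeric catalysts (DHQD)2AQN and (DHQ)2AQN, the one that delivers the 3R acid is used, and I have not assigned which one that is.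

Step 10 (formylation and cyclodehydration) may stall at the cyclic methyl acetal or give a poor formylation yield on the β-branched ester. The fallback goes through a lactone; it sets out from 17 and comes back at 20. Bu4NF removes the silyl group and the alkoxide closes onto the methyl ester to give (4S,5R,6S)-4-[2-(benzyloxy)ethyl]-5-(dimethoxymethyl)-6-methyloxan-2-one F5. Heating with tert-butoxybis(dimethylamino)methane (toluene, 80 °C) converts the lactone α-methylene into (3E,4R,5R,6S)-4-[2-(benzyloxy)ethyl]-3-[(dimethylamino)methylidene]-5-(dimethoxymethyl)-6-methyloxan-2-one F6. HCl in MeOH then effects the Korte rearrangement (lactone methanolysis, ring closure of the freed hydroxyl onto the enamine carbon with loss of dimethylamine) to 20.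

Step 11 (debenzylation) may partly reduce the ring double bond, and the hydroxy ester 21 can lactonise onto the C5 ester. The fallback moves debenzylation and oxidation ahead of ring formation; it sets out from 17 and comes back at 22. Hydrogenolysis of 17 gives methyl (3S)-3-[(2R,3S)-3-{[tert-butyl(dimethyl)silyl]oxy}-1,1-dimethoxybutan-2-yl]-5-hydroxypentanoate F7. TEMPO/NaClO2 oxidation gives (3S)-3-[(2R,3S)-3-{[tert-butyl(dimethyl)silyl]oxy}-1,1-dimethoxybutan-2-yl]-5-methoxy-5-oxopentanoic acid F8. Formylation with excess LiN(i-Pr)2 and HCO2Me (the carboxylate is a spectator), then HCl/MeOH/HC(OMe)3, closes the ring and esterifies the acid to methyl (2S,3R,4R)-3-(dimethoxymethyl)-4-(2-methoxy-2-oxoethyl)-2-methyl-3,4-dihydro-2H-pyran-5-carboxylate F9. LiOH (1.1 equiv, THF/H2O, 0 °C) then saponifies only the saturated methyl ester, since the conjugated C5 ester is much less electrophilic, giving 22.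

**Further compounds**

F1 | step 2 | methyl (E)-5-(benzyloxy)pent-2-enoate | COC(=O)/C=C/CCOCc1ccccc1
F2 | step 2 | trimethyl 2-[2-(benzyloxy)ethyl]propane-1,1,3-tricarboxylate (racemic) | COC(=O)CC(CCOCc1ccccc1)C(C(=O)OC)C(=O)OC
F3 | step 2 | 3-[2-(benzyloxy)ethyl]pentanedioic acid | OC(=O)CC(CCOCc1ccccc1)CC(=O)O
F4 | step 2 | 4-[2-(benzyloxy)ethyl]oxane-2,6-dione | O=C1CC(CCOCc2ccccc2)CC(=O)O1
F5 | step 10 | (4S,5R,6S)-4-[2-(benzyloxy)ethyl]-5-(dimethoxymethyl)-6-methyloxan-2-one | C[C@@H]1OC(=O)C[C@H](CCOCc2ccccc2)[C@H]1C(OC)OC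
F6 | step 10 | (3E,4R,5R,6S)-4-[2-(benzyloxy)ethyl]-3-[(dimethylamino)methylidene]-5-(dimethoxymethyl)-6-methyloxan-2-one | C[C@@H]1OC(=O)/C(=C/N(C)C)[C@H](CCOCc2ccccc2)[C@H]1C(OC)OC
F7 | step 11 | methyl (3S)-3-[(2R,3S)-3-{[tert-butyl(dimethyl)silyl]oxy}-1,1-dimethoxybutan-2-yl]-5-hydroxypentanoate | C[C@H](O[Si](C)(C)C(C)(C)C)[C@H](C(OC)OC)[C@H](CC(=O)OC)CCO
F8 | step 11 | (3S)-3-[(2R,3S)-3-{[tert-butyl(dimethyl)silyl]oxy}-1,1-dimethoxybutan-2-yl]-5-methoxy-5-oxopentanoic acid | C[C@H](O[Si](C)(C)C(C)(C)C)[C@H](C(OC)OC)[C@H](CC(=O)OC)CC(=O)O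
F9 | step 11 | methyl (2S,3R,4R)-3-(dimethoxymethyl)-4-(2-methoxy-2-oxoethyl)-2-methyl-3,4-dihydro-2H-pyran-5-carboxylate | COC(=O)C1=CO[C@@H](C)[C@H](C(OC)OC)[C@H]1CC(=O)OC
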